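In 10 min this flask had to grow chains while E took Z away, so I turned the question round and asked what short chains would have required.

    J + X → J.X (k1 = 0.073 L mol⁻¹ s⁻¹)
    Z → Q (k2 = 1.4 × 10⁻⁴ s⁻¹)
    Z + J → G + X (k3 = 0.013 L mol⁻¹ s⁻¹)
    E + Z → E.Z (k4 = 0.067 L mol⁻¹ s⁻¹)
    Z + G → X + G, rate k5*[G]*[Z] (k5 = 8.7 L mol⁻¹ s⁻¹)

Z 0.10 M; E 0.0500 M; J 1.1 mM; time 10 min

- average number of monomer units in a chain (chains begun, living or dead) at 10 min
- part of the Z that has reacted at 10 min

I let Z fall by its pseudo-first-order loss to E and to Q, held at the starting rate. This was rough, since I ignored the fall of E and the Z taken by the chains. That loss gave Z a lifetime τ of 4.78 min, shorter than the run, so I expected c near 87.7 %. Most of the Z left over would have needed τ long against the run, which my τ was not.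

A living end added 0.870 s⁻¹ at the charged c(Z), so the first chain could take in m = 219 units: growth rate times τ times the part of Z gone. Chains were born far more slowly than Z was lost, and their birth rate follows c(Z). Taking c(J) as steady, which was a rough assumption, births faded as Z did, and the average chain got 109 units, half of m. I called this n, my turnover count, the units taken in by the average chain begun. Short chains would have needed n near one, and my n stood far above that.

The forecast said dp 136 (120 to 150) and c 84 % (80 % to 88 %), from “a rough hand march through time rather than an exact integration”. My n lay below its dp.

The flask gave dp 134, which was 24.9 above n, and c 84.8 %. At the start of this flask E took Z at 0.00335 s⁻¹ per unit of Z, before any chain stood. At 10.0 min in this flask the living ends took it at 0.00251 s⁻¹, faster than E at 5.47 × 10⁻⁴ s⁻¹. For the neighbour flask charged with 0.040 M of Z, my τ stayed as it was and n scaled to 43.7, and that flask gave dp 48.2.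

(The numbers of this flask are those of an exercise, and the outcome is calculated.)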